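A ring share of 40.6 % is read at the close of the south, south-east and north runs, with substrate at 0.20 M and activator at 0.20 M, 0.30 M and 0.40 M in that order.

| flask | substrate | activator | remark | time |
|---|---|---|---|---|
| north | 0.20 M | 0.40 M | run made earlier |  |
| south | 0.20 M | 0.20 M | run made earlier |  |
| south-east | 0.20 M | 0.30 M | run made earlier |  |
| east | 0.30 M | 0.40 M | run made earlier |  |
| eta | 0.20 M | 0.400 M (fed, over 3.0 min) | all else is in the flask from the start; the feed brings no volume worth counting | 5.0 min |
| zeta | 0.20 M | 0.400 M | everything together at the start | 5.0 min |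
| alpha | 0.20 M (fed, over 3.0 min) | 0.400 M | all else is in the flask from the start; the feed brings no volume worth counting | 5.0 min |
| theta | 0.20 M (in portions, 5, over 3.0 min) | 0.400 M | first portion at the start, last at 3.0 min | 5.0 min |

| run | time / min | ring / % | open dimer / % |
|---|---|---|---|
| north | 0.667 | 40.5 | 60.2 |
| north | 2.00 | 40.2 | 59.2 |
| north | 3.00 | 41.3 | 58.8 |
| north | 5.00 | 41.0 | 58.5 |
| south | 1.33 | 37.2 | 61.5 |
| south | 2.50 | 38.4 | 60.5 |
| south | 4.00 | 40.0 | 61.6 |
| south | 5.00 | 40.5 | 60.5 |
| south-east | 1.33 | 40.2 | 59.5 |
| south-east | 2.50 | 40.5 | 59.6 |
| south-east | 4.00 | 39.9 | 59.6 |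
| south-east | 5.00 | 40.9 | 60.3 |
| east | 0.667 | 30.9 | 66.8 |
| east | 2.00 | 33.2 | 66.5 |
| east | 3.00 | 31.9 | 65.9 |
| east | 5.00 | 34.5 | 66.0 |

(each reading ± 1 percentage point)

- a species is counted by the substrate in it: one open dimer counts as two
- the earlier runs were read with a standard deviation of 1 percentage point
- a reading or a percentage of ring counts all its forms, free or not

- which flask leads in share of ring in ring plus open dimer ("all alike" within 1.5 percentage points) (eta / zeta / alpha / theta / all alike)
- share of ring in ring plus open dimer at the end, eta
- share of ring in ring plus open dimer at the end, zeta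
- share of ring in ring plus open dimer at the end, alpha
- share of ring in ring plus open dimer at the end, theta

Read it as a partition: an activated form either closes to ring or is caught by free substrate, and each catch costs a second substrate. Let K be the capture constant, a selectivity factor per molar, and let y = 2·K·c(substrate). Substrate held at a steady level then yields a ring share of 1/(1+y), and a batch yields ln(1+y)/y. The share 40.6 % gives y = 3.95, so K = 9.88 /M. For the east run, K gives 32.7 %, and its last pair of readings gives 34.3 %.

Two extremes bracket the flasks. Everything together, as in zeta, is the batch at 40.6 %, and y holds no activator, so I put eta there too. A feed holding c(substrate) near zero gives nearly 100 %, and the dimer is then a small correction. The north run, with alpha's activator charge, already reads 40.5 % and 60.2 % at 0.667 min, so I allow that time 4 lifetimes and take a substrate lifetime of 0.167 min. Alpha's feed of 0.0667 M/min then holds c(substrate) near 0.0111 M, which gives 82.0 %. Theta's portions of 0.0400 M stand 0.750 min apart, longer than that lifetime, so I count them as small separate batches, each giving 73.7 %.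

The forecast names alpha, with eta 41 %, zeta 40.7 %, alpha 88 % and theta 74 %: “Feeding substrate keeps free substrate low”. My alpha lies lower.

The flasks give eta 39.6 %, zeta 41.2 %, alpha 84.9 % and theta 74.8 %, so alpha leads.

    substrate + activator → activated form (k = 0.372 /M/s)
    activated form → ring (k = 0.702 /s)
    substrate + activated form → open dimer (k = 7.37 /M/s)
    crystals ⇌ ring, rate k4*(cs4 - [ring]) while solid is left; crystals form when [ring] > cs4 (solubility = 15.0 mM, k = 2.06 /s)

Through K, alpha's 84.9 % answers to a held level of 0.00900 M, and alpha stood at 0.0103 M of substrate at 2.50 min. Theta's 74.8 % stands beside the 73.7 % reckoned per portion. Alpha has come to rest: its substrate reads 0 % at 5.00 min, and going on to 50.0 min changes its ring, crystals counted, by 3.7 × 10⁻⁴ percentage points.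

(The data come from a simulation for substances that don't exist; noise was put on by code.)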